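**Retrosynthetic overview**

1. Feature: the cyclopentenone ring C1(=O)–C2(OMe)=C3(Ar)–C4–C5(OMe)(Ar), with C4 as the spiro carbon of the oxirane (C6 = oxirane CH2). The oxirane C4–O bond is trans to C5–OMe, which is the relationship expected when methanol adds to an oxirane-bridged oxyallyl zwitterion formed photochemically from a 4-pyranone.
2. Last ring: the oxirane, closed by the C4 alkoxide displacing a C6 tosylate; phenol desilylation follows.
3. Key disconnection: C3–C4 and C5–OMe, back to a 3,6-diaryl-4-pyranone and methanol. The cyclopentenone is the only carbocycle built. The C2 oxygen passes through this step as a pivalate and is methylated afterwards.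
4. Absolute configuration: an (S)-O-methylmandelate on the C6 oxygen turns the two ring antipodes into separable diastereomers.
5. Pyranone: from kojic acid by bromination at positions 6 and 3, one double Suzuki coupling with a silyl-protected 4-hydroxyphenylboronate, debenzylation and two acylations.

Key step: step 9

Remark: locants C1–C6 are those of the target as defined in line 1; pyranone positions follow kojic acid numbering (O1, CH2OH on position 2, enol oxygen on position 5); Ar = 4-(triisopropylsilyloxy)phenyl.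

**Route**

Step 1
Reactants: 1 4-(4,4,5,5-tetramethyl-1,3,2-dioxaborolan-2-yl)phenol
Product: 2 triisopropyl[4-(4,4,5,5-tetramethyl-1,3,2-dioxaborolan-2-yl)phenoxy]silane
Conditions: TIPSCl, imidazole, DMF, rt
Reagents that add atoms: triisopropylsilyl chloride, CC(C)[Si](Cl)(C(C)C)C(C)C
Why: Standard silylation of a phenol; the pinacol boronate is inert, and the bulky aryl silyl ether is chosen to tolerate the phosphate and carbonate bases used later and to fall to fluoride at the end.

Step 2
Reactants: 3 kojic acid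
Product: 4 6-bromo-5-hydroxy-2-(hydroxymethyl)-4H-pyran-4-one
Conditions: NBS (1.0 equiv), MeCN/H2O, 0 °C to rt
Reagents that add atoms: N-bromosuccinimide, BrN1C(=O)CCC1=O
Why: Electrophilic bromination of an enol: the free 5-hydroxyl makes position 6 the nucleophilic enol carbon, so substitution should occur there and not at position 3.

Step 3
Reactants: 4 6-bromo-5-hydroxy-2-(hydroxymethyl)-4H-pyran-4-one
Product: 5 5-(benzyloxy)-6-bromo-2-(hydroxymethyl)-4H-pyran-4-one
Conditions: BnBr, K2CO3, DMF, rt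
Reagents that add atoms: benzyl bromide, BrCc1ccccc1
Why: Williamson O-alkylation of the acidic enol hydroxyl (the primary alcohol is not ionised by K2CO3); the benzyl group masks the chelating 3-hydroxy-4-pyranone unit during bromination and coupling.

Step 4
Reactants: 5 5-(benzyloxy)-6-bromo-2-(hydroxymethyl)-4H-pyran-4-one
Product: 6 5-(benzyloxy)-3,6-dibromo-2-(hydroxymethyl)-4H-pyran-4-one
Conditions: NBS (1.1 equiv), DMF, 50 °C, dark
Reagents that add atoms: N-bromosuccinimide, BrN1C(=O)CCC1=O
Why: Electrophilic bromination at the only remaining ring CH, position 3, which is the nucleophilic β-carbon of the O1–C2=C3 enol ether unit.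

Step 5
Reactants: 6 5-(benzyloxy)-3,6-dibromo-2-(hydroxymethyl)-4H-pyran-4-one; 2 triisopropyl[4-(4,4,5,5-tetramethyl-1,3,2-dioxaborolan-2-yl)phenoxy]silane (2.5 equiv)
Product: 7 5-(benzyloxy)-2-(hydroxymethyl)-3,6-bis(Ar)-4H-pyran-4-one
Conditions: Pd(PPh3)4 (5 mol%), K3PO4, 1,4-dioxane/H2O (10:1), 90 °C
Reagents that add atoms: none
Why: Double Suzuki–Miyaura coupling; zerovalent palladium inserts readily into the vinylogous acyl bromide at position 6 and into the α-bromoenone at position 3, the latter as in isoflavone syntheses from 3-bromochromones, and both sites take the same aryl group.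

Step 6
Reactants: 7 5-(benzyloxy)-2-(hydroxymethyl)-3,6-bis(Ar)-4H-pyran-4-one
Product: 8 5-hydroxy-2-(hydroxymethyl)-3,6-bis(Ar)-4H-pyran-4-one
Conditions: H2 (1 atm), Pd/C, EtOAc, rt
Reagents that add atoms: none
Why: Hydrogenolysis of the O-benzyl enol ether; the aryl silyl ethers, the fully substituted pyranone ring and the hydroxymethyl group should persist at atmospheric pressure.

Step 7
Reactants: 8 5-hydroxy-2-(hydroxymethyl)-3,6-bis(Ar)-4H-pyran-4-one
Product: 9 2-(hydroxymethyl)-4-oxo-3,6-bis(Ar)-4H-pyran-5-yl pivalate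
Conditions: PivCl (1.05 equiv), Et3N, CH2Cl2, −40 to 0 °C
Reagents that add atoms: pivaloyl chloride, CC(C)(C)C(Cl)=O
Why: Chemoselective O-acylation: the acidic enol reacts as its ammonium enolate much faster than the neutral primary alcohol when no acyl-transfer catalyst is present.

Step 8
Reactants: 9 2-(hydroxymethyl)-4-oxo-3,6-bis(Ar)-4H-pyran-5-yl pivalate; 10 (S)-O-methylmandelic acid
Product: 11 5-(pivaloyloxy)-3,6-bis(Ar)-2-[(S)-O-methylmandeloyloxymethyl]-4H-pyran-4-one
Conditions: DCC, DMAP (10 mol%), CH2Cl2, 0 °C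
Reagents that add atoms: none
Why: Steglich esterification of the remaining primary alcohol; low temperature and catalytic DMAP limit epimerisation of the acid and leave the hindered pivalate in place.

Step 9
Reactants: 11 5-(pivaloyloxy)-3,6-bis(Ar)-2-[(S)-O-methylmandeloyloxymethyl]-4H-pyran-4-one
Product: 14 (4R,5R)-4-hydroxy-5-methoxy-4-[(S)-O-methylmandeloyloxymethyl]-2-(pivaloyloxy)-3,5-bis(Ar)cyclopent-2-en-1-one, via oxyallyl zwitterion 12 (not isolated), via enol adduct 13 (not isolated)
Conditions: hν (λ > 300 nm, Pyrex-filtered medium-pressure Hg lamp), degassed MeOH/THF (9:1, about 2 mM), 15 °C; then SiO2 chromatography to remove the (4S,5S)-ring diastereomer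
Reagents that add atoms: methanol, CO
Why: On excitation the pyranone undergoes a disrotatory four-electron electrocyclisation that joins ring positions 2 and 6 (the C3–C4 bond), so the cyclopentenone carbocycle appears as the oxirane-bridged oxyallyl zwitterion 12; methanol then adds to its aryl-bearing terminus C5 on the face away from the oxirane to give enol 13, and β-elimination from this enol breaks the benzylic oxirane bond C3–O, which leaves the former ring oxygen as the C4 hydroxyl. The closest known reaction type is the light-induced contraction of 4-pyranones to trans-4-hydroxy-5-alkoxycyclopentenones in alcohols or water. The five-membered ring is closed by this excited-state 4π electrocyclisation (a photochemical Nazarov-type closure) and by no ionic cyclisation. C4 and C5 are created together: the oxirane blocks one face, so methanol enters anti to it and C4–O ends trans to C5–OMe, whereas the direction of disrotation is not steered by the distant mandelate, so both ring antipodes should arise in similar amounts and the (S)-ester only converts them into 14 and its separable (4S,5S)-ring diastereomer. The step needs methanol to attack the aryl terminus and not the oxygen-bearing one, and this is why the C2 oxygen is an ester here: a methoxy group would hold the positive charge on its own carbon and draw methanol there, while the pivaloyloxy group is a poor π-donor, so the charge should reside on C5 next to the electron-rich 4-silyloxyphenyl ring. Light above 300 nm is absorbed by the diarylpyranone and not by the mandelate phenyl ring, and high dilution disfavours photodimerisation.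

Step 10
Reactants: 14 (4R,5R)-4-hydroxy-5-methoxy-4-[(S)-O-methylmandeloyloxymethyl]-2-(pivaloyloxy)-3,5-bis(Ar)cyclopent-2-en-1-one
Product: 16 (4R,5R)-4-hydroxy-4-(hydroxymethyl)-2,5-dimethoxy-3,5-bis(Ar)cyclopent-2-en-1-one, via diosphenol 15 (not isolated)
Conditions: K2CO3, MeOH/THF, 0 °C; then Me2SO4, 0 °C to rt
Reagents that add atoms: dimethyl sulfate, COS(=O)(=O)OC
Why: Carbonate-mediated transesterification removes the enol pivalate (an active ester) and the α-alkoxy ester, and the resulting diosphenolate 15 is O-methylated in the same pot (Williamson-type alkylation of the only anionic oxygen), which installs the C2 methyl ether without touching the two alcohols or the stereocentres.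

Step 11
Reactants: 16 (4R,5R)-4-hydroxy-4-(hydroxymethyl)-2,5-dimethoxy-3,5-bis(Ar)cyclopent-2-en-1-one
Product: 17 (4R,5R)-4-hydroxy-2,5-dimethoxy-4-(tosyloxymethyl)-3,5-bis(Ar)cyclopent-2-en-1-one
Conditions: TsCl, Et3N, DMAP (cat.), CH2Cl2, 0 °C to rt
Reagents that add atoms: p-toluenesulfonyl chloride, Cc1ccc(cc1)S(Cl)(=O)=O
Why: Selective sulfonylation of the primary C6 hydroxyl; the tertiary C4 hydroxyl does not react with TsCl under amine base.

Step 12
Reactants: 17 (4R,5R)-4-hydroxy-2,5-dimethoxy-4-(tosyloxymethyl)-3,5-bis(Ar)cyclopent-2-en-1-one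
Product: 18 (3R,4R)-4,6-dimethoxy-4,7-bis(Ar)-1-oxaspiro[2.4]hept-6-en-5-one
Conditions: NaH, THF, 0 °C
Reagents that add atoms: none
Why: Intramolecular Williamson etherification (3-exo-tet): the C4 alkoxide displaces the C6 tosylate, the C4–O bond is not broken so C4 keeps its configuration, and the closure should outrun retro-aldol opening of the alkoxide.

Step 13
Reactants: 18 (3R,4R)-4,6-dimethoxy-4,7-bis(Ar)-1-oxaspiro[2.4]hept-6-en-5-one
Product: 19 (3R,4R)-4,7-bis(4-hydroxyphenyl)-4,6-dimethoxy-1-oxaspiro[2.4]hept-6-en-5-one (CNP0504072.1)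
Conditions: TBAF, AcOH, THF, 0 °C
Reagents that add atoms: none
Why: Fluoride-induced desilylation of both aryl silyl ethers; buffering with acetic acid keeps the medium near neutral so that the vinyl oxirane and the tertiary benzylic methyl ether should survive.

**Compound list**

1 | 4-(4,4,5,5-tetramethyl-1,3,2-dioxaborolan-2-yl)phenol (4-hydroxyphenylboronic acid pinacol ester) | CC1(C)OB(OC1(C)C)c1ccc(O)cc1 | starting material
2 | triisopropyl[4-(4,4,5,5-tetramethyl-1,3,2-dioxaborolan-2-yl)phenoxy]silane | CC(C)[Si](Oc1ccc(cc1)B1OC(C)(C)C(C)(C)O1)(C(C)C)C(C)C | intermediate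
3 | kojic acid (5-hydroxy-2-(hydroxymethyl)-4H-pyran-4-one) | OCC1=CC(=O)C(O)=CO1 | starting material
4 | 6-bromo-5-hydroxy-2-(hydroxymethyl)-4H-pyran-4-one | OCC1=CC(=O)C(O)=C(Br)O1 | intermediate
5 | 5-(benzyloxy)-6-bromo-2-(hydroxymethyl)-4H-pyran-4-one | OCC1=CC(=O)C(OCc2ccccc2)=C(Br)O1 | intermediate
6 | 5-(benzyloxy)-3,6-dibromo-2-(hydroxymethyl)-4H-pyran-4-one | OCC1=C(Br)C(=O)C(OCc2ccccc2)=C(Br)O1 | intermediate
7 | 5-(benzyloxy)-2-(hydroxymethyl)-3,6-bis[4-(triisopropylsilyloxy)phenyl]-4H-pyran-4-one | OCC1=C(c2ccc(O[Si](C(C)C)(C(C)C)C(C)C)cc2)C(=O)C(OCc2ccccc2)=C(c2ccc(O[Si](C(C)C)(C(C)C)C(C)C)cc2)O1 | intermediate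
8 | 5-hydroxy-2-(hydroxymethyl)-3,6-bis[4-(triisopropylsilyloxy)phenyl]-4H-pyran-4-one | OCC1=C(c2ccc(O[Si](C(C)C)(C(C)C)C(C)C)cc2)C(=O)C(O)=C(c2ccc(O[Si](C(C)C)(C(C)C)C(C)C)cc2)O1 | intermediate
9 | 2-(hydroxymethyl)-4-oxo-3,6-bis[4-(triisopropylsilyloxy)phenyl]-4H-pyran-5-yl pivalate | OCC1=C(c2ccc(O[Si](C(C)C)(C(C)C)C(C)C)cc2)C(=O)C(OC(=O)C(C)(C)C)=C(c2ccc(O[Si](C(C)C)(C(C)C)C(C)C)cc2)O1 | intermediate
10 | (S)-O-methylmandelic acid ((S)-2-methoxy-2-phenylacetic acid) | CO[C@H](C(=O)O)c1ccccc1 | starting material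
11 | 5-(pivaloyloxy)-3,6-bis[4-(triisopropylsilyloxy)phenyl]-2-[(S)-O-methylmandeloyloxymethyl]-4H-pyran-4-one (key-step precursor) | CC(C)(C)C(=O)OC1=C(c2ccc(O[Si](C(C)C)(C(C)C)C(C)C)cc2)OC(COC(=O)[C@@H](OC)c2ccccc2)=C(c2ccc(O[Si](C(C)C)(C(C)C)C(C)C)cc2)C1=O | intermediate
12 | oxirane-bridged oxyallyl zwitterion (ring series leading to 14 drawn; the mirror-image ring series forms alongside and leads to the (4S,5S)-ring diastereomer of 14) | [O-]C1=C(OC(=O)C(C)(C)C)[C@]2(c3ccc(O[Si](C(C)C)(C(C)C)C(C)C)cc3)O[C@]2(COC(=O)[C@@H](OC)c3ccccc3)[C+]1c1ccc(O[Si](C(C)C)(C(C)C)C(C)C)cc1 | intermediate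
13 | enol adduct of 12 with methanol, oxirane still closed (ring series leading to 14 drawn) | OC1=C(OC(=O)C(C)(C)C)[C@]2(c3ccc(O[Si](C(C)C)(C(C)C)C(C)C)cc3)O[C@]2(COC(=O)[C@@H](OC)c3ccccc3)[C@]1(OC)c1ccc(O[Si](C(C)C)(C(C)C)C(C)C)cc1 | intermediate
14 | (4R,5R)-4-hydroxy-5-methoxy-4-[(S)-O-methylmandeloyloxymethyl]-2-(pivaloyloxy)-3,5-bis[4-(triisopropylsilyloxy)phenyl]cyclopent-2-en-1-one (key-step product) | CC(C)(C)C(=O)OC1=C(c2ccc(O[Si](C(C)C)(C(C)C)C(C)C)cc2)[C@@](O)(COC(=O)[C@@H](OC)c2ccccc2)[C@](OC)(c2ccc(O[Si](C(C)C)(C(C)C)C(C)C)cc2)C1=O | intermediate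
15 | (4R,5R)-2,4-dihydroxy-4-(hydroxymethyl)-5-methoxy-3,5-bis[4-(triisopropylsilyloxy)phenyl]cyclopent-2-en-1-one (diosphenol, present as its potassium enolate) | OC1=C(c2ccc(O[Si](C(C)C)(C(C)C)C(C)C)cc2)[C@@](O)(CO)[C@](OC)(c2ccc(O[Si](C(C)C)(C(C)C)C(C)C)cc2)C1=O | intermediate
16 | (4R,5R)-4-hydroxy-4-(hydroxymethyl)-2,5-dimethoxy-3,5-bis[4-(triisopropylsilyloxy)phenyl]cyclopent-2-en-1-one | COC1=C(c2ccc(O[Si](C(C)C)(C(C)C)C(C)C)cc2)[C@@](O)(CO)[C@](OC)(c2ccc(O[Si](C(C)C)(C(C)C)C(C)C)cc2)C1=O | intermediate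
17 | (4R,5R)-4-hydroxy-2,5-dimethoxy-4-(tosyloxymethyl)-3,5-bis[4-(triisopropylsilyloxy)phenyl]cyclopent-2-en-1-one | COC1=C(c2ccc(O[Si](C(C)C)(C(C)C)C(C)C)cc2)[C@@](O)(COS(=O)(=O)c2ccc(C)cc2)[C@](OC)(c2ccc(O[Si](C(C)C)(C(C)C)C(C)C)cc2)C1=O | intermediate
18 | (3R,4R)-4,6-dimethoxy-4,7-bis[4-(triisopropylsilyloxy)phenyl]-1-oxaspiro[2.4]hept-6-en-5-one | COC1=C(c2ccc(O[Si](C(C)C)(C(C)C)C(C)C)cc2)[C@@]2(CO2)[C@](OC)(c2ccc(O[Si](C(C)C)(C(C)C)C(C)C)cc2)C1=O | intermediate
19 | (3R,4R)-4,7-bis(4-hydroxyphenyl)-4,6-dimethoxy-1-oxaspiro[2.4]hept-6-en-5-one (CNP0504072.1) | COC1=C(c2ccc(O)cc2)[C@@]2(CO2)[C@](OC)(c2ccc(O)cc2)C1=O | target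

**Step count**

Total: 13 steps. Longest linear sequence: 12 steps (kojic acid 3 to target 19, steps 2–13); step 1 prepares the coupling partner.

**Steps most likely to fail**

1. Step 9. What may go wrong: methanol is captured at the ester-bearing oxyallyl terminus with loss of the pivaloyl group, the (pyranon-2-yl)methyl ester C–O bond heterolyses in the excited state, or the two diastereomers fail to separate. The fallback below removes the second and third problems; it does not cure misdirected capture. Fallback (sets out from 9, comes back at 14): the ring contraction is run on alcohol 9, which carries no ionisable acyloxymethyl group and no second chromophore. Irradiation in methanol under the same light regime should give the racemic trans product rac-(4R*,5R*)-4-hydroxy-4-(hydroxymethyl)-5-methoxy-2-(pivaloyloxy)-3,5-bis(Ar)cyclopent-2-en-1-one F1. Its primary hydroxyl is then esterified with 10 (DCC, catalytic DMAP, CH2Cl2, 0 °C; the tertiary hydroxyl does not react) to give 14 together with its ring diastereomer (4S,5S)-4-hydroxy-5-methoxy-4-[(S)-O-methylmandeloyloxymethyl]-2-(pivaloyloxy)-3,5-bis(Ar)cyclopent-2-en-1-one F2, which is removed by chromatography. The resolving acid is thus chosen on the ring-contracted alcohol and not fixed before the photoreaction.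

2. Step 10. What may go wrong: under carbonate in methanol the aryl silyl ethers are cleaved and the freed phenols methylated, or the diosphenolate degrades by dehydration across C3–C4 or by retro-aldol opening of the C4–C5 bond. Fallback (sets out from 14, comes back at 16): the two esters are removed one at a time without free alkoxide. Hydrazine acetate in DMF at 0 °C should cleave only the activated enol pivalate and give the diosphenol (4R,5R)-2,4-dihydroxy-5-methoxy-4-[(S)-O-methylmandeloyloxymethyl]-3,5-bis(Ar)cyclopent-2-en-1-one F3. (Trimethylsilyl)diazomethane in toluene/methanol methylates this acidic enol to (4R,5R)-4-hydroxy-2,5-dimethoxy-4-[(S)-O-methylmandeloyloxymethyl]-3,5-bis(Ar)cyclopent-2-en-1-one F4. The α-methoxy ester is then cleaved by Yb(OTf)3-catalysed methanolysis (chelation of the α-methoxy ester, neutral medium) to give 16.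

3. Step 4. What may go wrong: the second bromination stalls because the ring is deactivated by the bromine at position 6, or the reagent is consumed in oxidising the hydroxymethyl group. Fallback (sets out from 5, comes back at 7): the aryl groups are introduced one after the other. Suzuki–Miyaura coupling of 5 with 2 (1.2 equiv, Pd(PPh3)4, K3PO4, dioxane/H2O) at the vinylogous acyl bromide gives 5-(benzyloxy)-2-(hydroxymethyl)-6-[4-(triisopropylsilyloxy)phenyl]-4H-pyran-4-one F5. This more electron-rich pyranone is iodinated at position 3 (NIS, catalytic TFA, MeCN) to give 5-(benzyloxy)-2-(hydroxymethyl)-3-iodo-6-[4-(triisopropylsilyloxy)phenyl]-4H-pyran-4-one F6, and a second coupling with 2 gives 7.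

Further compounds
F1 | step 9 | rac-(4R*,5R*)-4-hydroxy-4-(hydroxymethyl)-5-methoxy-2-(pivaloyloxy)-3,5-bis[4-(triisopropylsilyloxy)phenyl]cyclopent-2-en-1-one (racemate; one enantiomer drawn) | CC(C)(C)C(=O)OC1=C(c2ccc(O[Si](C(C)C)(C(C)C)C(C)C)cc2)[C@@](O)(CO)[C@](OC)(c2ccc(O[Si](C(C)C)(C(C)C)C(C)C)cc2)C1=O
F2 | step 9 | (4S,5S)-4-hydroxy-5-methoxy-4-[(S)-O-methylmandeloyloxymethyl]-2-(pivaloyloxy)-3,5-bis[4-(triisopropylsilyloxy)phenyl]cyclopent-2-en-1-one (ring diastereomer of 14) | CC(C)(C)C(=O)OC1=C(c2ccc(O[Si](C(C)C)(C(C)C)C(C)C)cc2)[C@](O)(COC(=O)[C@@H](OC)c2ccccc2)[C@@](OC)(c2ccc(O[Si](C(C)C)(C(C)C)C(C)C)cc2)C1=O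
F3 | step 10 | (4R,5R)-2,4-dihydroxy-5-methoxy-4-[(S)-O-methylmandeloyloxymethyl]-3,5-bis[4-(triisopropylsilyloxy)phenyl]cyclopent-2-en-1-one | OC1=C(c2ccc(O[Si](C(C)C)(C(C)C)C(C)C)cc2)[C@@](O)(COC(=O)[C@@H](OC)c2ccccc2)[C@](OC)(c2ccc(O[Si](C(C)C)(C(C)C)C(C)C)cc2)C1=O
F4 | step 10 | (4R,5R)-4-hydroxy-2,5-dimethoxy-4-[(S)-O-methylmandeloyloxymethyl]-3,5-bis[4-(triisopropylsilyloxy)phenyl]cyclopent-2-en-1-one | COC1=C(c2ccc(O[Si](C(C)C)(C(C)C)C(C)C)cc2)[C@@](O)(COC(=O)[C@@H](OC)c2ccccc2)[C@](OC)(c2ccc(O[Si](C(C)C)(C(C)C)C(C)C)cc2)C1=O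
F5 | step 4 | 5-(benzyloxy)-2-(hydroxymethyl)-6-[4-(triisopropylsilyloxy)phenyl]-4H-pyran-4-one | OCC1=CC(=O)C(OCc2ccccc2)=C(c2ccc(O[Si](C(C)C)(C(C)C)C(C)C)cc2)O1
F6 | step 4 | 5-(benzyloxy)-2-(hydroxymethyl)-3-iodo-6-[4-(triisopropylsilyloxy)phenyl]-4H-pyran-4-one | OCC1=C(I)C(=O)C(OCc2ccccc2)=C(c2ccc(O[Si](C(C)C)(C(C)C)C(C)C)cc2)O1
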